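Locants: C1 bears the C7H2OBz arm, C2 is the vinylic CH, and C3, C4, C5 (benzoate) and C6 are the four carbinol carbons of the single carbocycle. All four ring oxygens lie on one face.
Cuts: first the two ester C–O bonds (O5, O7) and the C1=C2 π bond (back to a C1,C7-diol), then C1–C7 (back to a C1 ketone), and last the ring bond C2–C3.
Enabling feature: C2 is the only ring carbon without oxygen, and C3–C6 repeat the all-cis pattern of C1–C4 of an α-D-allopyranoside. The carbocycle is therefore a hex-5-enopyranoside whose ring oxygen has been exchanged for sugar C6.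
Forward: D-glucose → benzyl α-glucopyranoside → inversion at sugar C3 on the rigid pyranoside → 5,6-enol ether → cyclohexanone (the only ring closure) → C7 by methylenation → diol → dibenzoate → dehydration → debenzylation.
Stereochemistry: C4 and C6 are glucose C2 and C4 untouched, C5 comes from a substrate-controlled hydride reduction, and C3 is the α-anomeric centre carried through the rearrangement. A transient C1 carbinol only steers the elimination.

Key step: step 10

Assumption: plain locants C1–C7 are those of the target and sugar locants are always marked "sugar". The configuration written for the transient C1 carbinol centre (steps 12 to 15) is the predicted one and vanishes in step 15.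

Step 1
Reactants: 1 D-glucose; 2 benzyl alcohol
Product: 3 benzyl α-D-glucopyranoside
Conditions: 2 as solvent, sulfonic acid resin (H+ form), 90 °C
Reagents that add atoms: none
Why: Fischer glycosidation under equilibrating acid conditions should favour the pyranoside with the axial benzyloxy group through the anomeric effect, which fixes the α configuration that later becomes C3, and residual β anomer is to be removed when 4 is crystallised.

Step 2
Reactants: 3 benzyl α-D-glucopyranoside
Product: 4 benzyl 4,6-O-[(R)-benzylidene]-α-D-glucopyranoside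
Conditions: PhCH(OMe)2, CSA (cat.), MeCN, 50 °C; crystallisation
Reagents that add atoms: benzaldehyde dimethyl acetal, COC(OC)c1ccccc1
Why: Acid-catalysed transacetalisation should close the thermodynamically preferred trans-fused 1,3-dioxane across O4 and O6 with the phenyl group equatorial, which leaves only O2 and O3 free.

Step 3
Reactants: 4 benzyl 4,6-O-[(R)-benzylidene]-α-D-glucopyranoside
Product: 5 benzyl 2-O-benzyl-4,6-O-[(R)-benzylidene]-α-D-glucopyranoside
Conditions: BnBr (1.1 equiv), Bu4NHSO4 (cat.), aq NaOH, CH2Cl2, reflux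
Reagents that add atoms: benzyl bromide, BrCc1ccccc1
Why: Phase-transfer Williamson etherification with a limited amount of halide should alkylate mainly O2, the more acidic hydroxyl next to the anomeric centre of an α-glucoside, and the O3 isomer and the diether are separable by chromatography.

Step 4
Reactants: 5 benzyl 2-O-benzyl-4,6-O-[(R)-benzylidene]-α-D-glucopyranoside
Product: 6 benzyl 2-O-benzyl-4,6-O-[(R)-benzylidene]-α-D-ribo-hexopyranosid-3-ulose
Conditions: Dess–Martin periodinane, CH2Cl2, rt
Reagents that add atoms: none
Why: The Dess–Martin oxidation is neutral, so the 3-ulose should form without epimerisation at sugar C2 or C4 and without β-elimination.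

Step 5
Reactants: 6 benzyl 2-O-benzyl-4,6-O-[(R)-benzylidene]-α-D-ribo-hexopyranosid-3-ulose
Product: 7 benzyl 2-O-benzyl-4,6-O-[(R)-benzylidene]-α-D-allopyranoside
Conditions: NaBH4, MeOH/CH2Cl2, 0 °C
Reagents that add atoms: none
Why: In the rigid 4C1 chair the axial anomeric benzyloxy group shields the α face of the carbonyl group, so this borohydride reduction should deliver hydride from the β face and give the axial (allo) alcohol, which sets C5 of the target.

Step 6
Reactants: 7 benzyl 2-O-benzyl-4,6-O-[(R)-benzylidene]-α-D-allopyranoside; 8 2-(bromomethyl)naphthalene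
Product: 9 benzyl 2-O-benzyl-4,6-O-[(R)-benzylidene]-3-O-(2-naphthylmethyl)-α-D-allopyranoside
Conditions: NaH, DMF, 0 °C to rt
Reagents that add atoms: none
Why: Williamson etherification of the only free hydroxyl marks the future benzoate oxygen with the one ether that DDQ can later remove beside benzyl ethers.

Step 7
Reactants: 9 benzyl 2-O-benzyl-4,6-O-[(R)-benzylidene]-3-O-(2-naphthylmethyl)-α-D-allopyranoside
Product: 10 benzyl 2,4-di-O-benzyl-3-O-(2-naphthylmethyl)-α-D-allopyranoside
Conditions: BH3·THF, TMSOTf (cat.), CH2Cl2, 0 °C to rt; MeOH quench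
Reagents that add atoms: none
Why: In this regioselective reductive opening of a benzylidene acetal the Lewis acid should engage the less hindered O6, so hydride goes to the acetal carbon, the benzyl group stays on O4 and the primary hydroxyl is freed.

Step 8
Reactants: 10 benzyl 2,4-di-O-benzyl-3-O-(2-naphthylmethyl)-α-D-allopyranoside
Product: 11 benzyl 2,4-di-O-benzyl-6-deoxy-6-iodo-3-O-(2-naphthylmethyl)-α-D-allopyranoside
Conditions: I2, PPh3, imidazole, toluene, 70 °C
Reagents that add atoms: iodine, II
Why: The Appel-type (Garegg–Samuelsson) iodination should convert the only free, primary hydroxyl into the iodide by SN2 displacement without touching the ethers or the glycoside.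

Step 9
Reactants: 11 benzyl 2,4-di-O-benzyl-6-deoxy-6-iodo-3-O-(2-naphthylmethyl)-α-D-allopyranoside
Product: 12 benzyl 2,4-di-O-benzyl-6-deoxy-3-O-(2-naphthylmethyl)-α-D-ribo-hex-5-enopyranoside
Conditions: KOtBu, THF, 0 °C to rt
Reagents that add atoms: none
Why: E2 dehydroiodination with a bulky alkoxide can only take the hydrogen on sugar C5, so the exocyclic enol ether should form, and all ether groups tolerate the base.

Step 10
Reactants: 12 benzyl 2,4-di-O-benzyl-6-deoxy-3-O-(2-naphthylmethyl)-α-D-ribo-hex-5-enopyranoside
Product: 14 (2S,3S,4S,5S)-2,4,5-tris(benzyloxy)-3-(2-naphthylmethoxy)cyclohexan-1-one, via ring-opened oxocarbenium titanium enolate 13 (not isolated)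
Conditions: Ti(OiPr)Cl3 (1.2 equiv), CH2Cl2, −78 °C, short contact; H2O quench at −78 °C
Reagents that add atoms: none
Why: The tetravalent titanium Lewis acid binds the enol-ether ring oxygen of 12 and breaks the endocyclic bond between sugar C1 and O5, which gives 13 with a benzyloxy-stabilised oxocarbenium carbon at one chain end and a titanium enolate at the other. The enolate carbon (sugar C6, C2 of the target) then adds to the oxocarbenium carbon (sugar C1, C3 of the target) in an intramolecular Mukaiyama-aldol-type step, a 6-(enolendo)-exo-trig closure that makes the C2–C3 bond and the only carbocycle of the target. The closest known reaction type is the aprotic, aglycon-retaining form of the Ferrier carbocyclisation, which is established for ether-protected α-hex-5-enopyranosides. The one stereocentre that is re-formed, C3, is controlled by the anomeric configuration of 12: the two ends of 13 stay folded in the chair-like shape of the former pyranose and should recombine faster than the bond between sugar C1 and C2 rotates, so carbon enters where O5 left and the benzyloxy group remains cis to the C4 ether. The step needs endocyclic instead of exocyclic acetal cleavage and a product that keeps its β-benzyloxy group; the enolate character of the departing O5, the lone pair of the aglycon oxygen antiperiplanar to the breaking bond, the exclusive use of non-participating ethers, the absence of water and the cold quench should secure both. C4, C5 and C6 are spectators, and 14 (ketone = C1, CH2 = C2, all four ethers cis) is carried on without chromatography so that C6, now α to a carbonyl group, is not epimerised.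

Step 11
Reactants: 14 (2S,3S,4S,5S)-2,4,5-tris(benzyloxy)-3-(2-naphthylmethoxy)cyclohexan-1-one
Product: 15 all-cis 3,4,6-tris(benzyloxy)-1-methylidene-5-(2-naphthylmethoxy)cyclohexane (target locants)
Conditions: Cp2Ti(μ-CH2)(μ-Cl)AlMe2 (Tebbe reagent), pyridine (cat.), THF/toluene, −40 °C to rt
Reagents that add atoms: Cp2Ti(μ-CH2)(μ-Cl)AlMe2, C[Al-]1(C)C[Ti]([Cl+]1)(C1C=CC=C1)C1C=CC=C1
Why: The Tebbe olefination is not basic, so C7 should be attached to C1 without epimerising C6 and without expelling the β-benzyloxy group at C3, as is known for β-alkoxy cyclohexanones of this kind.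

Step 12
Reactants: 15 all-cis 3,4,6-tris(benzyloxy)-1-methylidene-5-(2-naphthylmethoxy)cyclohexane
Product: 16 3,4,6-tris(benzyloxy)-1-(hydroxymethyl)-5-(2-naphthylmethoxy)cyclohexan-1-ol (target locants) with the C1 hydroxyl trans and the C7 arm cis to the four ring ethers
Conditions: OsO4 (cat.), NMO, acetone/H2O, rt
Reagents that add atoms: N-methylmorpholine N-oxide, C[N+]1([O-])CCOCC1; water, O (both oxygens are passed on through catalytic OsO4, O=[Os](=O)(=O)=O)
Why: Catalytic osmium tetroxide dihydroxylation should take place on the alkene face opposite to the allylic C6 ether and the other three ring ethers, which places the C1 hydroxyl trans to them, the arrangement wanted in step 15.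

Step 13
Reactants: 16 3,4,6-tris(benzyloxy)-1-(hydroxymethyl)-5-(2-naphthylmethoxy)cyclohexan-1-ol
Product: 17 3,4,6-tris(benzyloxy)-1-(hydroxymethyl)cyclohexane-1,5-diol (target locants, configuration as in 16)
Conditions: DDQ, CH2Cl2/H2O, 0 °C to rt
Reagents that add atoms: none
Why: Oxidative ether cleavage with DDQ should strike only the electron-rich naphthylmethyl group, since benzyl ethers are harder to oxidise and the substrate holds no allylic alcohol that could be over-oxidised.

Step 14
Reactants: 17 3,4,6-tris(benzyloxy)-1-(hydroxymethyl)cyclohexane-1,5-diol; 18 benzoyl chloride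
Product: 19 [5-(benzoyloxy)-3,4,6-tris(benzyloxy)-1-hydroxycyclohexyl]methyl benzoate (target locants, configuration as in 16)
Conditions: 18 (2.3 equiv), pyridine, DMAP (cat.), CH2Cl2, 0 °C to rt
Reagents that add atoms: none
Why: Pyridine-mediated acylation should esterify the primary C7 and the secondary C5 hydroxyl, while the hindered tertiary C1 hydroxyl stays free.

Step 15
Reactants: 19 [5-(benzoyloxy)-3,4,6-tris(benzyloxy)-1-hydroxycyclohexyl]methyl benzoate
Product: 21 [(3S,4S,5R,6R)-5-(benzoyloxy)-3,4,6-tris(benzyloxy)cyclohex-1-en-1-yl]methyl benzoate, via C1 chlorosulfite ester 20 (not isolated)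
Conditions: SOCl2, pyridine, CH2Cl2, 0 °C
Reagents that add atoms: none
Why: In this E2 dehydration through 20 the favoured chair holds the C7 arm equatorial and the C1–O bond axial, and the only ring hydrogen antiperiplanar to that bond sits on C2 because the axial site on C6 is filled by its benzyloxy group, so the C1=C2 alkene should form, in line with the general tendency of axial tertiary alcohols to give endocyclic alkenes.

Step 16
Reactants: 21 [(3S,4S,5R,6R)-5-(benzoyloxy)-3,4,6-tris(benzyloxy)cyclohex-1-en-1-yl]methyl benzoate
Product: 22 [(3S,4S,5R,6R)-5-(benzoyloxy)-3,4,6-trihydroxycyclohex-1-en-1-yl]methyl benzoate (target)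
Conditions: BCl3, pentamethylbenzene, CH2Cl2, −78 °C; MeOH quench at −78 °C, no basic work-up
Reagents that add atoms: none
Why: Lewis-acid dealkylation of benzyl ethers in the presence of an arene cation scavenger should remove the three benzyl groups at low temperature without reducing the alkene or cleaving the benzoates, and the base-free work-up should keep the C5 benzoate from migrating to its cis neighbours.

Compound list
1 | D-glucose | O=C[C@H](O)[C@@H](O)[C@H](O)[C@H](O)CO | starting material
2 | benzyl alcohol | OCc1ccccc1 | starting material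
3 | benzyl α-D-glucopyranoside | OC[C@H]1O[C@H](OCc2ccccc2)[C@H](O)[C@@H](O)[C@@H]1O | intermediate
4 | benzyl 4,6-O-[(R)-benzylidene]-α-D-glucopyranoside | C(c1ccccc1)O[C@H]1O[C@@H]2CO[C@@H](c3ccccc3)O[C@H]2[C@H](O)[C@H]1O | intermediate
5 | benzyl 2-O-benzyl-4,6-O-[(R)-benzylidene]-α-D-glucopyranoside | C(c1ccccc1)O[C@H]1O[C@@H]2CO[C@@H](c3ccccc3)O[C@H]2[C@H](O)[C@H]1OCc1ccccc1 | intermediate
6 | benzyl 2-O-benzyl-4,6-O-[(R)-benzylidene]-α-D-ribo-hexopyranosid-3-ulose | C(c1ccccc1)O[C@H]1O[C@@H]2CO[C@@H](c3ccccc3)O[C@H]2C(=O)[C@H]1OCc1ccccc1 | intermediate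
7 | benzyl 2-O-benzyl-4,6-O-[(R)-benzylidene]-α-D-allopyranoside | C(c1ccccc1)O[C@H]1O[C@@H]2CO[C@@H](c3ccccc3)O[C@H]2[C@@H](O)[C@H]1OCc1ccccc1 | intermediate
8 | 2-(bromomethyl)naphthalene | BrCc1ccc2ccccc2c1 | starting material
9 | benzyl 2-O-benzyl-4,6-O-[(R)-benzylidene]-3-O-(2-naphthylmethyl)-α-D-allopyranoside | C(c1ccccc1)O[C@H]1O[C@@H]2CO[C@@H](c3ccccc3)O[C@H]2[C@@H](OCc2ccc3ccccc3c2)[C@H]1OCc1ccccc1 | intermediate
10 | benzyl 2,4-di-O-benzyl-3-O-(2-naphthylmethyl)-α-D-allopyranoside | OC[C@H]1O[C@H](OCc2ccccc2)[C@H](OCc2ccccc2)[C@H](OCc2ccc3ccccc3c2)[C@@H]1OCc1ccccc1 | intermediate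
11 | benzyl 2,4-di-O-benzyl-6-deoxy-6-iodo-3-O-(2-naphthylmethyl)-α-D-allopyranoside | IC[C@H]1O[C@H](OCc2ccccc2)[C@H](OCc2ccccc2)[C@H](OCc2ccc3ccccc3c2)[C@@H]1OCc1ccccc1 | intermediate
12 | benzyl 2,4-di-O-benzyl-6-deoxy-3-O-(2-naphthylmethyl)-α-D-ribo-hex-5-enopyranoside | C=C1O[C@H](OCc2ccccc2)[C@H](OCc2ccccc2)[C@H](OCc2ccc3ccccc3c2)[C@@H]1OCc1ccccc1 | intermediate
13 | ring-opened oxocarbenium titanium enolate (zwitterion from cleavage of the sugar C1–O5 bond of 12, trichloro(isopropoxy)titanate on the enolate oxygen) | C=C(O[Ti-](Cl)(Cl)(Cl)OC(C)C)[C@@H](OCc1ccccc1)[C@@H](OCc1ccc2ccccc2c1)[C@@H](OCc1ccccc1)C=[O+]Cc1ccccc1 | intermediate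
14 | (2S,3S,4S,5S)-2,4,5-tris(benzyloxy)-3-(2-naphthylmethoxy)cyclohexan-1-one (all four ethers cis) | O=C1C[C@H](OCc2ccccc2)[C@H](OCc2ccccc2)[C@H](OCc2ccc3ccccc3c2)[C@@H]1OCc1ccccc1 | intermediate
15 | all-cis 3,4,6-tris(benzyloxy)-1-methylidene-5-(2-naphthylmethoxy)cyclohexane (target locants) | C=C1C[C@H](OCc2ccccc2)[C@H](OCc2ccccc2)[C@H](OCc2ccc3ccccc3c2)[C@@H]1OCc1ccccc1 | intermediate
16 | 3,4,6-tris(benzyloxy)-1-(hydroxymethyl)-5-(2-naphthylmethoxy)cyclohexan-1-ol (target locants; C1–OH trans, C7 cis to the four ring ethers) | OC[C@]1(O)C[C@H](OCc2ccccc2)[C@H](OCc2ccccc2)[C@H](OCc2ccc3ccccc3c2)[C@@H]1OCc1ccccc1 | intermediate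
17 | 3,4,6-tris(benzyloxy)-1-(hydroxymethyl)cyclohexane-1,5-diol (target locants; configuration as in 16) | OC[C@]1(O)C[C@H](OCc2ccccc2)[C@H](OCc2ccccc2)[C@H](O)[C@@H]1OCc1ccccc1 | intermediate
18 | benzoyl chloride | O=C(Cl)c1ccccc1 | starting material
19 | [5-(benzoyloxy)-3,4,6-tris(benzyloxy)-1-hydroxycyclohexyl]methyl benzoate (target locants; configuration as in 16) | O=C(OC[C@]1(O)C[C@H](OCc2ccccc2)[C@H](OCc2ccccc2)[C@H](OC(=O)c2ccccc2)[C@@H]1OCc1ccccc1)c1ccccc1 | intermediate
20 | C1 chlorosulfite ester of 19 | O=C(OC[C@]1(OS(=O)Cl)C[C@H](OCc2ccccc2)[C@H](OCc2ccccc2)[C@H](OC(=O)c2ccccc2)[C@@H]1OCc1ccccc1)c1ccccc1 | intermediate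
21 | [(3S,4S,5R,6R)-5-(benzoyloxy)-3,4,6-tris(benzyloxy)cyclohex-1-en-1-yl]methyl benzoate | O=C(OCC1=C[C@H](OCc2ccccc2)[C@H](OCc2ccccc2)[C@H](OC(=O)c2ccccc2)[C@@H]1OCc1ccccc1)c1ccccc1 | intermediate
22 | [(3S,4S,5R,6R)-5-(benzoyloxy)-3,4,6-trihydroxycyclohex-1-en-1-yl]methyl benzoate | O=C(OCC1=C[C@H](O)[C@H](O)[C@H](OC(=O)c2ccccc2)[C@@H]1O)c1ccccc1 | target

Total step count: 16. Longest linear sequence: 16 (fully linear from D-glucose).

Steps most likely to fail

Step 10. Three things may go wrong.
- The syn-axial oxygens on sugar C1 and C3 may chelate titanium and divert the cleavage to the exocyclic acetal bond, with loss of the aglycon.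
- Bond rotation within 13 may erode the configuration at C3.
- The β-benzyloxy ketone may lose benzyl alcohol during the quench.

The fallback sets out from 12 and runs the rearrangement reductively with iBu3Al in toluene. The aluminium reagent should trigger the same endocyclic cleavage and the same C2–C3 closure. It then reduces the carbonyl group in the same flask by β-hydride transfer from the face opposite to the ring ethers. This should give the elimination-proof all-cis 2,4,5-tris(benzyloxy)-3-(2-naphthylmethoxy)cyclohexan-1-ol F1. Dess–Martin oxidation of F1 directly before the methylenation comes back to the route at 14.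

Step 15. Three things may go wrong.
- The C7 benzoate carbonyl may capture the positive charge that develops at C1.
- Chloride may substitute at C1.
- A C7 hydrogen may be lost to give an exocyclic double bond.

The fallback fixes the alkene position by cross-coupling instead of elimination and sets out from 14. Kinetic deprotonation at the unhindered C2 methylene with KN(SiMe3)2 in THF at −78 °C, followed by trapping at that temperature with N-(5-chloro-2-pyridyl)bis(trifluoromethanesulfonimide), should give all-cis 3,4,6-tris(benzyloxy)-5-(2-naphthylmethoxy)cyclohex-1-en-1-yl trifluoromethanesulfonate F2. Stille coupling of F2 with Bu3SnCH2OH (Pd(PPh3)4, LiCl, dioxane, heat) should give [3,4,6-tris(benzyloxy)-5-(2-naphthylmethoxy)cyclohex-1-en-1-yl]methanol F3. DDQ in wet CH2Cl2 at 0 °C should then free [3,4,6-tris(benzyloxy)-5-hydroxycyclohex-1-en-1-yl]methanol F4. Dibenzoylation of F4 with 18 in pyridine comes back to the route at 21.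

Step 16. The Lewis acid may ionise the allylic C3–O or C7–O bond, or acid may promote migration of the C5 benzoate to a cis neighbour. The fallback sets out from 21 and replaces Lewis-acid dealkylation with photo-oxidative debenzylation, using DDQ in wet CH2Cl2 under visible-light irradiation. This is a neutral process that turns each benzyl ether into an aldehyde and a free hydroxyl. It leads directly to 22 and makes no new compound (entry F0).

Further compounds
F1 | step 10 | all-cis 2,4,5-tris(benzyloxy)-3-(2-naphthylmethoxy)cyclohexan-1-ol | O[C@@H]1C[C@H](OCc2ccccc2)[C@H](OCc2ccccc2)[C@H](OCc2ccc3ccccc3c2)[C@@H]1OCc1ccccc1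
F2 | step 15 | all-cis 3,4,6-tris(benzyloxy)-5-(2-naphthylmethoxy)cyclohex-1-en-1-yl trifluoromethanesulfonate | O=S(=O)(OC1=C[C@H](OCc2ccccc2)[C@H](OCc2ccccc2)[C@H](OCc2ccc3ccccc3c2)[C@@H]1OCc1ccccc1)C(F)(F)F
F3 | step 15 | [3,4,6-tris(benzyloxy)-5-(2-naphthylmethoxy)cyclohex-1-en-1-yl]methanol | OCC1=C[C@H](OCc2ccccc2)[C@H](OCc2ccccc2)[C@H](OCc2ccc3ccccc3c2)[C@@H]1OCc1ccccc1
F4 | step 15 | [3,4,6-tris(benzyloxy)-5-hydroxycyclohex-1-en-1-yl]methanol | OCC1=C[C@H](OCc2ccccc2)[C@H](OCc2ccccc2)[C@H](O)[C@@H]1OCc1ccccc1
F0 | step 16 | none | none
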